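**Retrosynthetic overview**
1. Ring C is disconnected first at O1–C2 (Mitsunobu etherification). The C3–C4 bond follows; it is made together with the C3 stereocentre by an amine-catalysed addition of arylacetaldehyde 14 to the ring A ortho-quinone methide 19.
2. The CH2–CHO unit of 14 is traced back to the ester carbon on C1' of resorcylate 7 (ester to aldehyde, then one-carbon homologation). The hydrogen bond of the 2'-hydroxyl to the ester decides which oxygen takes prenyl (O4') and which takes silyl (O2').
3. The strategy rests on ring B being a 4,6-disubstituted resorcinol: oxygen on C2' and C4', carbon on C1' (bound to C3) and on C5' (the quaternary carbon of the 1,1-dimethylallyl group). A β-keto ester and an α-substituted β-methoxyacrylate give exactly this pattern, with C1'–C6' formed by addition–elimination and C3'–C4' by Claisen closure.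
4. Order of rings: ring B is built (step 3), ring A is bought as 2,4-dihydroxybenzaldehyde, and ring C is closed last (step 14).

Key step: step 3

Remark on the chemistry: every ester in the benzannulation is a methyl ester, so the methoxide set free cannot exchange ester groups. This ester is a spectator and is reduced in step 6.
Remark on the chemistry: the sense of induction in step 13 is assigned from the usual shielding model of diarylprolinol silyl ether E-enamines. By that model the (S)-catalyst would lead to 3S, so the (R)-catalyst is used.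

**Step 1**
Reactants: 1 methyl 3,3-dimethylpent-4-enoate; 2 methyl formate
Product: 3 methyl 2-formyl-3,3-dimethylpent-4-enoate (racemic aldehyde in equilibrium with its hydroxymethylene enol)
Conditions: LiN(iPr)2, THF, −78 °C; then 2, −78 °C → rt; 1 M HCl
Reagents that add atoms: none
Why: Crossed Claisen condensation (α-formylation), in which the lithium enolate of 1 is acylated by the small, non-enolisable ester 2, self-condensation is held back by the neighbouring quaternary carbon, and deprotonation of 3 by the released methoxide drives the equilibrium; the enolisable C2 centre is erased in step 2.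

**Step 2**
Reactants: 3 methyl 2-formyl-3,3-dimethylpent-4-enoate
Product: 4 methyl (E)-2-(methoxymethylene)-3,3-dimethylpent-4-enoate (may form as a mixture of geometric isomers; drawn E)
Conditions: Me2SO4, K2CO3, DMF, rt
Reagents that add atoms: dimethyl sulfate, COS(=O)(=O)OC
Why: O-alkylation of the ambident β-oxo ester enolate by a hard electrophile in a dipolar aprotic solvent (the standard β-methoxyacrylate preparation), with C-methylation blocked by the adjacent quaternary carbon and the alkene geometry irrelevant because it is lost in enolate 6.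

**Step 3**
Reactants: 4 methyl (E)-2-(methoxymethylene)-3,3-dimethylpent-4-enoate; 5 methyl acetoacetate
Product: 7 methyl 2,4-dihydroxy-5-(2-methylbut-3-en-2-yl)benzoate, via acetylglutaconate enolate 6 (not isolated)
Conditions: KOtBu (1.1 equiv), DME–DMPU, 0 → 85 °C; then KOtBu (2.5 equiv), 85 °C; 1 M HCl
Reagents that add atoms: none
Why: The potassium enolate of 5 adds through C2 to the methoxymethylene carbon of 4 and methoxide is expelled (vinylic addition–elimination, C1'–C6' bond), the adduct being drained at once as the fully conjugated enolate 6, whose low C5'–C6' bond order lets either geometry of 4 reach the cisoid form needed for closure. With further KOtBu the acetyl methyl group is deprotonated and its carbon acylates the methyl ester (Dieckmann-type Claisen condensation, 6-(enolendo)-exo-trig closure of ring B, C3'–C4' bond), and loss of methanol followed by double enolisation delivers the resorcylate as its dipotassium salt. The closest known reactions are the Michael–Dieckmann condensation of acetoacetates with crotonates to dihydroresorcylates, the condensation of acetoacetates with alkoxymethylenemalonates, and the alkoxide-induced isomerisation of 6-methyl-2-pyranone-5-carboxylates to resorcylates. No stereocentre is formed and the regiochemistry is fixed by connectivity, C2 of 5 becoming C1' and the α-carbon of 4 becoming C5'. The selectivity needed is C- over O-acylation: lactonisation through the enolate oxygen is also a six-ring closure and is not excluded kinetically, but the methoxide set free re-opens that lactone whereas C-acylation ends in an aromatic bis-phenoxide, so the equilibria should drain to 7. All ester and ether alkyl groups are methyl, so methoxide cannot scramble them, and the quaternary allylic carbon carries no hydrogen through which the vinyl group could migrate under base.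

**Step 4**
Reactants: 7 methyl 2,4-dihydroxy-5-(2-methylbut-3-en-2-yl)benzoate; 8 prenyl bromide (1-bromo-3-methylbut-2-ene)
Product: 9 methyl 2-hydroxy-5-(2-methylbut-3-en-2-yl)-4-(3-methylbut-2-enyloxy)benzoate
Conditions: K2CO3, acetone, reflux
Reagents that add atoms: none
Why: Williamson ether synthesis that tells the two phenols apart, since the 2-hydroxyl is hydrogen-bonded to the ester carbonyl while the 4-hydroxyl para to the ester is the more acidic and is ionised by K2CO3, and the primary allylic bromide is small enough to reach it beside the tert-alkyl group.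

**Step 5**
Reactants: 9 methyl 2-hydroxy-5-(2-methylbut-3-en-2-yl)-4-(3-methylbut-2-enyloxy)benzoate
Product: 10 methyl 5-(2-methylbut-3-en-2-yl)-4-(3-methylbut-2-enyloxy)-2-(triisopropylsilyloxy)benzoate
Conditions: TIPSOTf, 2,6-lutidine, CH2Cl2, 0 °C → rt
Reagents that add atoms: triisopropylsilyl triflate, CC(C)[Si](OS(=O)(=O)C(F)(F)F)(C(C)C)C(C)C
Why: O-silylation of the chelated, poorly nucleophilic phenol calls for the triflate, and the bulky triisopropylsilyl ether is chosen because it resists O-to-O migration and mild base in steps 6 to 14 and leaves with fluoride, without acid, at the end.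

**Step 6**
Reactants: 10 methyl 5-(2-methylbut-3-en-2-yl)-4-(3-methylbut-2-enyloxy)-2-(triisopropylsilyloxy)benzoate
Product: 11 [5-(2-methylbut-3-en-2-yl)-4-(3-methylbut-2-enyloxy)-2-(triisopropylsilyloxy)phenyl]methanol
Conditions: iBu2AlH, CH2Cl2, −78 → −20 °C; aq. potassium sodium tartrate
Reagents that add atoms: none
Why: Full hydride reduction of the benzoate to the benzylic alcohol, in which the aluminium alkoxide formed at low temperature is too weakly nucleophilic to take over the neighbouring silyl group and the alkenes and aryl ethers are inert.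

**Step 7**
Reactants: 11 [5-(2-methylbut-3-en-2-yl)-4-(3-methylbut-2-enyloxy)-2-(triisopropylsilyloxy)phenyl]methanol
Product: 12 5-(2-methylbut-3-en-2-yl)-4-(3-methylbut-2-enyloxy)-2-(triisopropylsilyloxy)benzaldehyde
Conditions: MnO2, CH2Cl2, rt
Reagents that add atoms: none
Why: Heterogeneous MnO2 oxidation is selective for benzylic alcohols, stops at the aldehyde and is neutral, so the silyl ether, the prenyl ether and both alkenes are left alone.

**Step 8**
Reactants: 12 5-(2-methylbut-3-en-2-yl)-4-(3-methylbut-2-enyloxy)-2-(triisopropylsilyloxy)benzaldehyde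
Product: 13 (E)-2-{2-[5-(2-methylbut-3-en-2-yl)-4-(3-methylbut-2-enyloxy)-2-(triisopropylsilyloxy)phenyl]ethenyl}-4,4,5,5-tetramethyl-1,3,2-dioxaborolane
Conditions: CH2(Bpin)2, lithium 2,2,6,6-tetramethylpiperidide, THF, 0 °C; then 12, −78 °C → rt; H2O
Reagents that add atoms: bis(4,4,5,5-tetramethyl-1,3,2-dioxaborolan-2-yl)methane, CC1(C)OB(CB2OC(C)(C)C(C)(C)O2)OC1(C)C
Why: Boron–Wittig olefination, in which the α-boryl carbanion adds to the non-enolisable aldehyde and syn B–O elimination gives the E-alkenylboronate; it is preferred to a methoxymethylene Wittig reaction because it avoids the acid hydrolysis of a styryl enol ether, which would endanger the prenyl ether.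

**Step 9**
Reactants: 13 (E)-alkenylboronate
Product: 14 2-[5-(2-methylbut-3-en-2-yl)-4-(3-methylbut-2-enyloxy)-2-(triisopropylsilyloxy)phenyl]acetaldehyde
Conditions: NaBO3·4H2O, THF–H2O, rt
Reagents that add atoms: sodium perborate, [Na+].[O-]OB=O
Why: Perborate oxidation of the C–B bond (1,2-shift of the alkenyl group from boron to oxygen) gives the enol borate and, after hydrolysis and tautomerisation, the arylacetaldehyde under mild conditions that neither epoxidise alkenes nor cleave aryl triisopropylsilyl ethers.

**Step 10**
Reactants: 15 2,4-dihydroxybenzaldehyde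
Product: 16 2-hydroxy-4-(triisopropylsilyloxy)benzaldehyde
Conditions: TIPSCl (1 equiv), imidazole, CH2Cl2, 0 °C → rt
Reagents that add atoms: triisopropylsilyl chloride, CC(C)[Si](Cl)(C(C)C)C(C)C
Why: Chemoselective O-silylation, since the 4-hydroxyl is free and the more acidic while the 2-hydroxyl is hydrogen-bonded to the formyl group, so one equivalent of the bulky chloride should react at O4 only.

**Step 11**
Reactants: 16 2-hydroxy-4-(triisopropylsilyloxy)benzaldehyde
Product: 17 2-(hydroxymethyl)-5-(triisopropylsilyloxy)phenol
Conditions: NaBH4, THF–MeOH, 0 °C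
Reagents that add atoms: none
Why: Borohydride reduction of the aldehyde to the salicyl alcohol, which leaves the aryl silyl ether untouched at 0 °C.

**Step 12**
Reactants: 17 2-(hydroxymethyl)-5-(triisopropylsilyloxy)phenol
Product: 18 2-[(4-methylphenyl)sulfonylmethyl]-5-(triisopropylsilyloxy)phenol
Conditions: p-TolSO2H (freshly prepared), CH2Cl2, rt
Reagents that add atoms: p-toluenesulfinic acid, Cc1ccc(cc1)S(=O)O
Why: SN1-type sulfone synthesis, in which the sulfinic acid ionises the electron-rich ortho-hydroxybenzyl alcohol to a quinone-methide-like cation that is captured at sulfur, the sulfone being the thermodynamic product.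

**Step 13**
Reactants: 14 arylacetaldehyde; 18 ring A sulfone
Product: 21 2-{(2R)-3-hydroxy-2-[5-(2-methylbut-3-en-2-yl)-4-(3-methylbut-2-enyloxy)-2-(triisopropylsilyloxy)phenyl]propyl}-5-(triisopropylsilyloxy)phenol, via ortho-quinone methide 19 (not isolated), via (3R)-chroman-2-ol lactol 20 (not isolated)
Conditions: (R)-α,α-diphenylprolinol trimethylsilyl ether (20 mol%), K2CO3, CH2Cl2, 0 °C; then NaBH4, MeOH, 0 °C
Reagents that add atoms: none
Why: Base-induced loss of sulfinate from 18 gives 19, whose exocyclic CH2 is attacked by the E-enamine of 14 on the face left open by the diphenyl(silyloxy)methyl group of the (R)-catalyst (enamine-catalysed formal [4+2], Michael addition then hemiacetalisation), which forms C3–C4 and sets C3 as R, and immediate NaBH4 reduction of lactol 20 removes the epimerisable aldehyde.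

**Step 14**
Reactants: 21 (R)-diol
Product: 22 (3R)-3-[5-(2-methylbut-3-en-2-yl)-4-(3-methylbut-2-enyloxy)-2-(triisopropylsilyloxy)phenyl]-7-(triisopropylsilyloxy)chroman
Conditions: PPh3, DIAD, THF, 0 °C → rt
Reagents that add atoms: none
Why: Intramolecular Mitsunobu etherification (6-exo-tet), in which the primary alcohol is activated as its alkoxyphosphonium salt and displaced by the only free phenol, closing ring C at O1–C2 without touching C3.

**Step 15**
Reactants: 22 bis-silyl isoflavan
Product: 23 manuifolin D, (3R)-3-[2-hydroxy-5-(2-methylbut-3-en-2-yl)-4-(3-methylbut-2-enyloxy)phenyl]chroman-7-ol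
Conditions: Bu4NF, AcOH, THF, 0 °C
Reagents that add atoms: none
Why: Fluoride-mediated desilylation cleaves both aryl silyl ethers (strong Si–F bond, good phenoxide leaving groups), and the AcOH buffer keeps the medium near neutral so the prenyl ether, the alkenes and C3 are unaffected.

**Compound list**
1 | methyl 3,3-dimethylpent-4-enoate | COC(=O)CC(C)(C)C=C | starting material
2 | methyl formate | COC=O | starting material
3 | methyl 2-formyl-3,3-dimethylpent-4-enoate (racemic, enolisable) | COC(=O)C(C=O)C(C)(C)C=C | intermediate
4 | methyl (E)-2-(methoxymethylene)-3,3-dimethylpent-4-enoate | CO/C=C(/C(=O)OC)C(C)(C)C=C | intermediate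
5 | methyl acetoacetate | COC(=O)CC(C)=O | starting material
6 | dimethyl 4-acetyl-2-(2-methylbut-3-en-2-yl)pent-2-enedioate, present as its potassium enolate (geometry mobile) | COC(=O)C(=CC(C(C)=O)C(=O)OC)C(C)(C)C=C | intermediate
7 | methyl 2,4-dihydroxy-5-(2-methylbut-3-en-2-yl)benzoate | COC(=O)c1cc(C(C)(C)C=C)c(O)cc1O | intermediate
8 | prenyl bromide | CC(C)=CCBr | starting material
9 | methyl 2-hydroxy-5-(2-methylbut-3-en-2-yl)-4-(3-methylbut-2-enyloxy)benzoate | COC(=O)c1cc(C(C)(C)C=C)c(OCC=C(C)C)cc1O | intermediate
10 | methyl 5-(2-methylbut-3-en-2-yl)-4-(3-methylbut-2-enyloxy)-2-(triisopropylsilyloxy)benzoate | COC(=O)c1cc(C(C)(C)C=C)c(OCC=C(C)C)cc1O[Si](C(C)C)(C(C)C)C(C)C | intermediate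
11 | [5-(2-methylbut-3-en-2-yl)-4-(3-methylbut-2-enyloxy)-2-(triisopropylsilyloxy)phenyl]methanol | OCc1cc(C(C)(C)C=C)c(OCC=C(C)C)cc1O[Si](C(C)C)(C(C)C)C(C)C | intermediate
12 | 5-(2-methylbut-3-en-2-yl)-4-(3-methylbut-2-enyloxy)-2-(triisopropylsilyloxy)benzaldehyde | O=Cc1cc(C(C)(C)C=C)c(OCC=C(C)C)cc1O[Si](C(C)C)(C(C)C)C(C)C | intermediate
13 | (E)-alkenyl pinacol boronate of ring B | CC1(C)OB(/C=C/c2cc(C(C)(C)C=C)c(OCC=C(C)C)cc2O[Si](C(C)C)(C(C)C)C(C)C)OC1(C)C | intermediate
14 | 2-[5-(2-methylbut-3-en-2-yl)-4-(3-methylbut-2-enyloxy)-2-(triisopropylsilyloxy)phenyl]acetaldehyde | O=CCc1cc(C(C)(C)C=C)c(OCC=C(C)C)cc1O[Si](C(C)C)(C(C)C)C(C)C | intermediate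
15 | 2,4-dihydroxybenzaldehyde | O=Cc1ccc(O)cc1O | starting material
16 | 2-hydroxy-4-(triisopropylsilyloxy)benzaldehyde | O=Cc1ccc(O[Si](C(C)C)(C(C)C)C(C)C)cc1O | intermediate
17 | 2-(hydroxymethyl)-5-(triisopropylsilyloxy)phenol | OCc1ccc(O[Si](C(C)C)(C(C)C)C(C)C)cc1O | intermediate
18 | 2-[(4-methylphenyl)sulfonylmethyl]-5-(triisopropylsilyloxy)phenol | Cc1ccc(cc1)S(=O)(=O)Cc1ccc(O[Si](C(C)C)(C(C)C)C(C)C)cc1O | intermediate
19 | 6-methylidene-3-(triisopropylsilyloxy)cyclohexa-2,4-dien-1-one | C=C1C=CC(O[Si](C(C)C)(C(C)C)C(C)C)=CC1=O | intermediate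
20 | (3R)-3-aryl-7-(triisopropylsilyloxy)chroman-2-ol (both anomers at C2) | C=CC(C)(C)c1cc([C@@H]2C(O)Oc3cc(O[Si](C(C)C)(C(C)C)C(C)C)ccc3C2)c(O[Si](C(C)C)(C(C)C)C(C)C)cc1OCC=C(C)C | intermediate
21 | (R)-diol (primary alcohol and free ring A phenol) | C=CC(C)(C)c1cc([C@H](CO)Cc2ccc(O[Si](C(C)C)(C(C)C)C(C)C)cc2O)c(O[Si](C(C)C)(C(C)C)C(C)C)cc1OCC=C(C)C | intermediate
22 | (3R)-7,2'-bis-O-triisopropylsilyl manuifolin D | C=CC(C)(C)c1cc([C@@H]2COc3cc(O[Si](C(C)C)(C(C)C)C(C)C)ccc3C2)c(O[Si](C(C)C)(C(C)C)C(C)C)cc1OCC=C(C)C | intermediate
23 | manuifolin D | C=CC(C)(C)c1cc([C@@H]2COc3cc(O)ccc3C2)c(O)cc1OCC=C(C)C | target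

**Step count**
Total: 15 steps. Longest linear sequence: 12 steps (steps 1–9, then 13–15). Ring A needs 3 steps (10–12).

**Steps most likely to fail**

1. Step 3.
   - What may go wrong: conjugate addition may be sluggish, because the acceptor carries a single ester, is deactivated by the methoxy donor and is branched at the α-carbon. The sequence may also stall after O-acylation (lactonisation), or the acetyl group may be lost by retro-Claisen cleavage before the ring closes.
   - Fallback: it sets out from 15 and comes back at 12, taking ring B from a bought arene and bypassing steps 1–7. O-alkylation of 15 with 8 (K2CO3, acetone) at the non-chelated hydroxyl gives 2-hydroxy-4-(3-methylbut-2-enyloxy)benzaldehyde F1. Silylation (TIPSOTf, 2,6-lutidine) gives 4-(3-methylbut-2-enyloxy)-2-(triisopropylsilyloxy)benzaldehyde F2. An aromatic Claisen rearrangement (N,N-diethylaniline, about 190 °C) then moves the prenyl group with allylic inversion to C5, since C3 is walled in by the silyl ether, and gives 4-hydroxy-5-(2-methylbut-3-en-2-yl)-2-(triisopropylsilyloxy)benzaldehyde F3. Mitsunobu etherification of F3 with 3-methylbut-2-en-1-ol (PPh3, DIAD) returns to the route at 12.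

2. Step 13.
   - What may go wrong: enantiopurity may erode through enolisation of the α-aryl aldehyde that is in equilibrium with the lactol. An uncatalysed, carbonate-mediated background addition, N-alkylation of the catalyst and oligomerisation of the quinone methide are further risks.
   - Fallback: it sets out from 14 and 17 and comes back at 21, replacing catalysis by auxiliary control (Evans alkylation).
   - Ring A part: phenol-selective allylation of 17 (allyl bromide, K2CO3, acetone) gives [2-(allyloxy)-4-(triisopropylsilyloxy)phenyl]methanol F4. Treatment with CBr4 and PPh3 gives 2-(allyloxy)-4-(triisopropylsilyloxy)benzyl bromide F5, which is used crude.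
   - Ring B part: Pinnick oxidation of 14 (NaClO2, NaH2PO4, excess 2-methylbut-2-ene) gives the arylacetic acid F6. Acylation of (R)-4-benzyloxazolidin-2-one through the pivaloyl mixed anhydride (PivCl, Et3N, LiCl) gives the N-arylacetyl imide F7.
   - Coupling: the Z-enolate of F7 (NaN(SiMe3)2, THF, −78 °C) is alkylated by F5 on the face away from the benzyl group and gives the (R)-configured alkylated imide F8. LiBH4 releases the auxiliary and gives the (R)-primary alcohol allyl ether F9. Zerovalent palladium (Pd(PPh3)4, morpholine) removes the allyl group in preference to the more substituted prenyl ether and returns to the route at 21.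

3. Step 9.
   - What may go wrong: the arylacetaldehyde may self-condense by aldol reaction or be over-oxidised in the mildly basic perborate medium. Before that, in step 8, the bulky boryl carbanion may add poorly to the ortho-silyloxy aldehyde.
   - Fallback: it sets out from 12 and comes back at 14, bypassing 13. Corey–Chaykovsky epoxidation (trimethylsulfonium iodide, NaH, DMSO–THF, 0 °C) gives the racemic aryl oxirane F10. A Meinwald rearrangement with a catalytic Lewis acid (InCl3, THF, rt) opens the epoxide at the electron-rich benzylic carbon, and a 1,2-hydride shift leads to 14.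

**Further compounds**
F1 | step 3 | 2-hydroxy-4-(3-methylbut-2-enyloxy)benzaldehyde | O=Cc1ccc(OCC=C(C)C)cc1O
F2 | step 3 | 4-(3-methylbut-2-enyloxy)-2-(triisopropylsilyloxy)benzaldehyde | O=Cc1ccc(OCC=C(C)C)cc1O[Si](C(C)C)(C(C)C)C(C)C
F3 | step 3 | 4-hydroxy-5-(2-methylbut-3-en-2-yl)-2-(triisopropylsilyloxy)benzaldehyde | O=Cc1cc(C(C)(C)C=C)c(O)cc1O[Si](C(C)C)(C(C)C)C(C)C
F4 | step 13 | [2-(allyloxy)-4-(triisopropylsilyloxy)phenyl]methanol | OCc1ccc(O[Si](C(C)C)(C(C)C)C(C)C)cc1OCC=C
F5 | step 13 | 2-(allyloxy)-4-(triisopropylsilyloxy)benzyl bromide | BrCc1ccc(O[Si](C(C)C)(C(C)C)C(C)C)cc1OCC=C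
F6 | step 13 | 2-[5-(2-methylbut-3-en-2-yl)-4-(3-methylbut-2-enyloxy)-2-(triisopropylsilyloxy)phenyl]acetic acid | OC(=O)Cc1cc(C(C)(C)C=C)c(OCC=C(C)C)cc1O[Si](C(C)C)(C(C)C)C(C)C
F7 | step 13 | (R)-4-benzyl-3-(arylacetyl)oxazolidin-2-one | O=C1OC[C@@H](Cc2ccccc2)N1C(=O)Cc1cc(C(C)(C)C=C)c(OCC=C(C)C)cc1O[Si](C(C)C)(C(C)C)C(C)C
F8 | step 13 | (4R)-4-benzyl-3-[(2R)-2-aryl-3-(2-allyloxy-4-triisopropylsilyloxyphenyl)propanoyl]oxazolidin-2-one | O=C1OC[C@@H](Cc2ccccc2)N1C(=O)[C@H](Cc1ccc(O[Si](C(C)C)(C(C)C)C(C)C)cc1OCC=C)c1cc(C(C)(C)C=C)c(OCC=C(C)C)cc1O[Si](C(C)C)(C(C)C)C(C)C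
F9 | step 13 | (2R)-2-aryl-3-(2-allyloxy-4-triisopropylsilyloxyphenyl)propan-1-ol | C=CC(C)(C)c1cc([C@H](CO)Cc2ccc(O[Si](C(C)C)(C(C)C)C(C)C)cc2OCC=C)c(O[Si](C(C)C)(C(C)C)C(C)C)cc1OCC=C(C)C
F10 | step 9 | 2-[5-(2-methylbut-3-en-2-yl)-4-(3-methylbut-2-enyloxy)-2-(triisopropylsilyloxy)phenyl]oxirane (racemic) | C1OC1c1cc(C(C)(C)C=C)c(OCC=C(C)C)cc1O[Si](C(C)C)(C(C)C)C(C)C
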